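The target is the ester of a (2S)-2-isopropenyl-2,3-dihydrobenzofuran-5-ylmethanol with (Z)-2-hexylidene-3-methylsuccinic acid. Everything rests on opening the dihydrofuran ring at O1–C2 and C3–C3a: the atoms O1, C2 and C3, with the isopropenyl group on C2, are one isoprene unit spanning a phenol oxygen and its ortho carbon. A single palladium-catalysed diene heteroannulation of methyl 4-hydroxy-3-iodobenzoate (an ortho-iodophenol carrying a para ester handle) with isoprene forms both bonds, the ring and the C2 stereocentre. The acid part is then grown on the derived benzylic alcohol from (R)-lactic acid by triflate inversion and a Z-selective olefination with hexanal.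

Key step: step 1

Assumption: which antipode of the chiral phosphine gives the (2S) ring carbon is settled by a test run with each; the (2S)-forming one is used.

Step 1
Reactants: 1 methyl 4-hydroxy-3-iodobenzoate; 2 isoprene
Product: 3 methyl (2S)-2-(prop-1-en-2-yl)-2,3-dihydro-1-benzofuran-5-carboxylate
Conditions: Pd2(dba)3·CHCl3 (2.5 mol%), chiral sulfinamide–monophosphine ligand (TY-Phos type, 10 mol%), NaOPh (2 equiv), 2 (4 equiv), CH2Cl2, 40 °C, sealed tube
Reagents that add atoms: none
Why: Oxidative addition of the aryl iodide to the ligated zerovalent palladium is followed by syn-carbopalladation of the unsubstituted vinyl group of isoprene, the aryl carbon bonding to its CH2 terminus; this makes the C3–C3a bond and a π-allylpalladium unit over the other three diene carbons. The tethered phenoxide then attacks the allyl terminus next to the new C–C bond (Tsuji–Trost-type allylic etherification), which forms O1–C2 and closes the five-membered ring in a 5-exo mode. The closest known reaction type is the Larock heteroannulation of 1,3-dienes with ortho-halophenols, for which enantioselective versions with chiral monophosphines are established. The C2 stereocentre is under ligand control, because the two allyl faces equilibrate by π–σ–π interconversion through the unsubstituted CH2 terminus and the chiral phosphine selects the face on which the C–O bond forms. The step needs insertion at the right alkene (secured by the methyl group that hinders the other double bond), five- over seven-membered closure (secured by ring size) and tolerance of the ester (inert to these conditions; it also makes the phenol acidic enough to be fully ionised by NaOPh).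

Step 2
Reactants: 3 methyl (2S)-2-(prop-1-en-2-yl)-2,3-dihydro-1-benzofuran-5-carboxylate
Product: 4 [(2S)-2-(prop-1-en-2-yl)-2,3-dihydro-1-benzofuran-5-yl]methanol
Conditions: i-Bu2AlH (2.5 equiv), CH2Cl2, −78 to 0 °C; aq. potassium sodium tartrate
Reagents that add atoms: none
Why: Aluminium hydride reduction of an aryl ester to the benzylic alcohol, under which the aryl ether, the isopropenyl group and the C2 stereocentre are inert.

Step 3
Reactants: 4 [(2S)-2-(prop-1-en-2-yl)-2,3-dihydro-1-benzofuran-5-yl]methanol; 5 (R)-lactic acid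
Product: 8 [(2S)-2-(prop-1-en-2-yl)-2,3-dihydro-1-benzofuran-5-yl]methyl (2R)-2-hydroxypropanoate, via benzylic mesylate 6 (not isolated), via benzylic chloride 7 (not isolated)
Conditions: MsCl, i-Pr2NEt, CH2Cl2, 0 °C to rt; concentrate; then 5, Cs2CO3, DMF, rt
Reagents that add atoms: none
Why: Sulfonylation of the electron-rich benzylic alcohol collapses to the benzylic chloride, which O-alkylates caesium (R)-lactate (carboxylate SN2 alkylation) without touching the lactate stereocentre, and the amine-buffered conditions avoid HCl addition to the isopropenyl group.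

Step 4
Reactants: 8 [(2S)-2-(prop-1-en-2-yl)-2,3-dihydro-1-benzofuran-5-yl]methyl (2R)-2-hydroxypropanoate
Product: 9 [(2S)-2-(prop-1-en-2-yl)-2,3-dihydro-1-benzofuran-5-yl]methyl (2R)-2-{[(trifluoromethyl)sulfonyl]oxy}propanoate
Conditions: Tf2O, 2,6-lutidine, CH2Cl2, −78 °C; cold short silica plug, used at once
Reagents that add atoms: trifluoromethanesulfonic anhydride, O=S(=O)(OS(=O)(=O)C(F)(F)F)C(F)(F)F
Why: O-Triflation of an α-hydroxy ester with a hindered pyridine base leaves the C–O bond intact (retention) and gives a configurationally defined, highly SN2-reactive α-triflyloxy ester, while the buffer protects the acid-labile 4-alkoxybenzyl-type ester.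

Step 5
Reactants: 10 bromoacetyl bromide; 11 2-(trimethylsilyl)ethanol
Product: 12 2-(trimethylsilyl)ethyl bromoacetate
Conditions: pyridine, CH2Cl2, 0 °C
Reagents that add atoms: none
Why: Esterification of a primary alcohol by an acid bromide, the acyl bromide reacting far faster than the alkyl bromide.

Step 6
Reactants: 12 2-(trimethylsilyl)ethyl bromoacetate; 13 diphenyl phosphite
Product: 14 2-(trimethylsilyl)ethyl 2-(diphenoxyphosphoryl)acetate
Conditions: Et3N, CH2Cl2, 0 °C to rt
Reagents that add atoms: none
Why: Michaelis–Becker-type P-alkylation of the diaryl phosphite with an α-bromo ester, the usual entry to diaryl phosphonoacetates for Z-selective olefination.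

Step 7
Reactants: 9 [(2S)-2-(prop-1-en-2-yl)-2,3-dihydro-1-benzofuran-5-yl]methyl (2R)-2-{[(trifluoromethyl)sulfonyl]oxy}propanoate; 14 2-(trimethylsilyl)ethyl 2-(diphenoxyphosphoryl)acetate
Product: 15 4-{[(2S)-2-(prop-1-en-2-yl)-2,3-dihydro-1-benzofuran-5-yl]methyl} 1-[2-(trimethylsilyl)ethyl] (3S)-2-(diphenoxyphosphoryl)-3-methylbutanedioate (both C2 epimers; 3S only because phosphorus raises the priority of C2, the spatial arrangement is that of the target)
Conditions: 14 (2 equiv), NaH (2 equiv), THF, 0 °C; then 9, 0 °C to rt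
Reagents that add atoms: none
Why: SN2 displacement of a secondary α-triflyloxy ester by a soft stabilised carbanion, which for malonate-type nucleophiles goes with clean Walden inversion, so the (2R)-triflate sets the methyl-bearing stereocentre in the configuration of the target, and the epimeric phosphonate carbon disappears in step 8.

Step 8
Reactants: 15 the phosphonosuccinate from step 7; 16 hexanal
Product: 17 2-(trimethylsilyl)ethyl (2Z)-2-[(2R)-1-oxo-1-{[(2S)-2-(prop-1-en-2-yl)-2,3-dihydro-1-benzofuran-5-yl]methoxy}propan-2-yl]oct-2-enoate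
Conditions: NaH (1.05 equiv), THF, 0 °C; then 16, −78 to 0 °C
Reagents that add atoms: none
Why: Z-selective Horner–Wadsworth–Emmons olefination with an α-substituted diaryl phosphonate, whose anion adds irreversibly to the aldehyde and eliminates fast, should place the pentyl chain cis to the ester and trans to the branched substituent, and the stereocentre is not enolised because the base is consumed by the far more acidic P–CH–CO position.

Step 9
Reactants: 17 the 2-(trimethylsilyl)ethyl ester from step 8
Product: 18 (2Z)-2-[(2R)-1-oxo-1-{[(2S)-2-(prop-1-en-2-yl)-2,3-dihydro-1-benzofuran-5-yl]methoxy}propan-2-yl]oct-2-enoic acid (target)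
Conditions: Bu4NF, THF, 0 °C; AcOH quench
Reagents that add atoms: none
Why: Fluoride-induced fragmentation of the 2-(trimethylsilyl)ethyl ester frees the acrylic acid without acid and without palladium, so the acid-labile 4-alkoxybenzyl-type ester and the allylic aryl ether of the ring are spared, and at 0 °C the α-stereocentre should survive.

Compound list
1 | methyl 4-hydroxy-3-iodobenzoate | COC(=O)c1ccc(O)c(I)c1 | starting material
2 | isoprene | C=CC(C)=C | starting material
3 | methyl (2S)-2-(prop-1-en-2-yl)-2,3-dihydro-1-benzofuran-5-carboxylate | C=C(C)[C@@H]1Cc2cc(C(=O)OC)ccc2O1 | intermediate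
4 | [(2S)-2-(prop-1-en-2-yl)-2,3-dihydro-1-benzofuran-5-yl]methanol | C=C(C)[C@@H]1Cc2cc(CO)ccc2O1 | intermediate
5 | (R)-lactic acid | C[C@@H](O)C(=O)O | starting material
6 | [(2S)-2-(prop-1-en-2-yl)-2,3-dihydro-1-benzofuran-5-yl]methyl methanesulfonate (not isolated) | C=C(C)[C@@H]1Cc2cc(COS(C)(=O)=O)ccc2O1 | intermediate
7 | (2S)-5-(chloromethyl)-2-(prop-1-en-2-yl)-2,3-dihydro-1-benzofuran (not isolated) | C=C(C)[C@@H]1Cc2cc(CCl)ccc2O1 | intermediate
8 | [(2S)-2-(prop-1-en-2-yl)-2,3-dihydro-1-benzofuran-5-yl]methyl (2R)-2-hydroxypropanoate | C=C(C)[C@@H]1Cc2cc(COC(=O)[C@@H](C)O)ccc2O1 | intermediate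
9 | [(2S)-2-(prop-1-en-2-yl)-2,3-dihydro-1-benzofuran-5-yl]methyl (2R)-2-{[(trifluoromethyl)sulfonyl]oxy}propanoate | C=C(C)[C@@H]1Cc2cc(COC(=O)[C@@H](C)OS(=O)(=O)C(F)(F)F)ccc2O1 | intermediate
10 | bromoacetyl bromide | BrCC(=O)Br | starting material
11 | 2-(trimethylsilyl)ethanol | C[Si](C)(C)CCO | starting material
12 | 2-(trimethylsilyl)ethyl bromoacetate | BrCC(=O)OCC[Si](C)(C)C | intermediate
13 | diphenyl phosphite | O=[PH](Oc1ccccc1)Oc1ccccc1 | starting material
14 | 2-(trimethylsilyl)ethyl 2-(diphenoxyphosphoryl)acetate | C[Si](C)(C)CCOC(=O)CP(=O)(Oc1ccccc1)Oc1ccccc1 | intermediate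
15 | 4-{[(2S)-2-(prop-1-en-2-yl)-2,3-dihydro-1-benzofuran-5-yl]methyl} 1-[2-(trimethylsilyl)ethyl] (3S)-2-(diphenoxyphosphoryl)-3-methylbutanedioate, both C2 epimers | C=C(C)[C@@H]1Cc2cc(COC(=O)[C@H](C)C(C(=O)OCC[Si](C)(C)C)P(=O)(Oc3ccccc3)Oc3ccccc3)ccc2O1 | intermediate
16 | hexanal | CCCCCC=O | starting material
17 | 2-(trimethylsilyl)ethyl (2Z)-2-[(2R)-1-oxo-1-{[(2S)-2-(prop-1-en-2-yl)-2,3-dihydro-1-benzofuran-5-yl]methoxy}propan-2-yl]oct-2-enoate | C=C(C)[C@@H]1Cc2cc(COC(=O)[C@H](C)/C(=C/CCCCC)C(=O)OCC[Si](C)(C)C)ccc2O1 | intermediate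
18 | (2Z)-2-[(2R)-1-oxo-1-{[(2S)-2-(prop-1-en-2-yl)-2,3-dihydro-1-benzofuran-5-yl]methoxy}propan-2-yl]oct-2-enoic acid | C=C(C)[C@@H]1Cc2cc(COC(=O)[C@H](C)/C(=C/CCCCC)C(=O)O)ccc2O1 | target

Total step count: 9. Longest linear sequence: 7 (steps 1, 2, 3, 4, 7, 8, 9); steps 5 and 6 prepare the phosphonate.

Steps most likely to fail

Step 8. The α-branched phosphonate anion may add to hexanal slowly and with poor discrimination, so that the alkene forms as an E/Z mixture. The fallback sets out from 4 (and uses 11) and comes back at 17; it fixes the geometry by syn-addition to an alkyne instead. Alcohol 4 is acylated with racemic 2-bromopropanoyl bromide (pyridine, CH2Cl2, 0 °C) to [(2S)-2-(prop-1-en-2-yl)-2,3-dihydro-1-benzofuran-5-yl]methyl 2-bromopropanoate F1. Commercial oct-2-ynoic acid is esterified with 11 (DCC, cat. DMAP) to 2-(trimethylsilyl)ethyl oct-2-ynoate F2. Syn-hydrostannation (Bu3SnH, Pd(PPh3)4, THF) puts tin on the α-carbon and should give 2-(trimethylsilyl)ethyl (2E)-2-(tributylstannyl)oct-2-enoate F3. Iododestannylation (I2, CH2Cl2, 0 °C) then gives, with retention, 2-(trimethylsilyl)ethyl (2E)-2-iodooct-2-enoate F4. The iodine must sit on C2, trans to the pentyl chain; hydroiodination of the ynoic acid would give the useless 3-iodo isomer. F1 and F4 are joined by a stereoconvergent nickel-catalysed reductive cross-coupling (NiBr2·glyme, chiral bis(oxazoline) ligand, Mn powder, DMA, 0 °C), in which the α-ester radical from either bromide enantiomer is captured by the chiral alkenylnickel species; this gives 17 with the alkene geometry retained. This reaction class is established for α-halo esters with aryl iodides and for benzylic chlorides with alkenyl bromides, but not for an α-iodoacrylate, which is why it is held in reserve. Any minor C-α epimer would be removed on a chiral stationary phase.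

Step 1. Facial discrimination in the C–O ring closure may be insufficient (low ee), made worse if iodide displaces the chiral phosphine, or insertion may occur at the methyl-bearing alkene. The fallback sets out from 1 and comes back at 3; it closes the ring by epoxide opening. Stille coupling of 1 with tributyl(3-methylbut-2-en-1-yl)stannane (Pd(PPh3)4, DMF, 90 °C) gives methyl 4-hydroxy-3-(3-methylbut-2-en-1-yl)benzoate F5. Shi epoxidation (KHSO5, K2CO3, the fructose-derived ketone antipode that gives the R epoxide) gives methyl 3-{[(2R)-3,3-dimethyloxiran-2-yl]methyl}-4-hydroxybenzoate F6. With K2CO3 in MeOH the phenoxide opens the epoxide at the secondary carbon with inversion (5-exo) to give methyl (2S)-2-(2-hydroxypropan-2-yl)-2,3-dihydro-1-benzofuran-5-carboxylate F7. Dehydration of the tertiary alcohol with Burgess reagent gives 3.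

Step 9. Fluoride may act as a base, causing epimerisation at the α-carbon, migration of the alkene into conjugation with the benzylic ester, or acyl transfer through the cyclic anhydride. The fallback sets out from 10, uses 13, 9 and 16, and comes back at 18; it masks the acid as a trichloroethyl ester that is removed reductively without base. 10 and 2,2,2-trichloroethanol (pyridine, CH2Cl2) give 2,2,2-trichloroethyl bromoacetate F8. 13 and Et3N convert it into 2,2,2-trichloroethyl 2-(diphenoxyphosphoryl)acetate F9. Its sodium salt displaces the triflate of 9 with inversion to give the trichloroethyl analogue of 15 F10. Olefination with 16 as in step 8 gives the trichloroethyl analogue of 17 F11. Zn dust in AcOH/THF (0 °C to rt) then gives 18.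

Further compounds
F1 | step 8 | [(2S)-2-(prop-1-en-2-yl)-2,3-dihydro-1-benzofuran-5-yl]methyl 2-bromopropanoate (racemic at the bromine-bearing carbon) | C=C(C)[C@@H]1Cc2cc(COC(=O)C(C)Br)ccc2O1
F2 | step 8 | 2-(trimethylsilyl)ethyl oct-2-ynoate | CCCCCC#CC(=O)OCC[Si](C)(C)C
F3 | step 8 | 2-(trimethylsilyl)ethyl (2E)-2-(tributylstannyl)oct-2-enoate | CCCCC/C=C(/[Sn](CCCC)(CCCC)CCCC)C(=O)OCC[Si](C)(C)C
F4 | step 8 | 2-(trimethylsilyl)ethyl (2E)-2-iodooct-2-enoate | CCCCC/C=C(/I)C(=O)OCC[Si](C)(C)C
F5 | step 1 | methyl 4-hydroxy-3-(3-methylbut-2-en-1-yl)benzoate | COC(=O)c1ccc(O)c(CC=C(C)C)c1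
F6 | step 1 | methyl 3-{[(2R)-3,3-dimethyloxiran-2-yl]methyl}-4-hydroxybenzoate | COC(=O)c1ccc(O)c(C[C@H]2OC2(C)C)c1
F7 | step 1 | methyl (2S)-2-(2-hydroxypropan-2-yl)-2,3-dihydro-1-benzofuran-5-carboxylate | CC(C)(O)[C@@H]1Cc2cc(C(=O)OC)ccc2O1
F8 | step 9 | 2,2,2-trichloroethyl bromoacetate | BrCC(=O)OCC(Cl)(Cl)Cl
F9 | step 9 | 2,2,2-trichloroethyl 2-(diphenoxyphosphoryl)acetate | O=C(CP(=O)(Oc1ccccc1)Oc1ccccc1)OCC(Cl)(Cl)Cl
F10 | step 9 | 4-{[(2S)-2-(prop-1-en-2-yl)-2,3-dihydro-1-benzofuran-5-yl]methyl} 1-(2,2,2-trichloroethyl) (3S)-2-(diphenoxyphosphoryl)-3-methylbutanedioate, both C2 epimers | C=C(C)[C@@H]1Cc2cc(COC(=O)[C@H](C)C(C(=O)OCC(Cl)(Cl)Cl)P(=O)(Oc3ccccc3)Oc3ccccc3)ccc2O1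
F11 | step 9 | 2,2,2-trichloroethyl (2Z)-2-[(2R)-1-oxo-1-{[(2S)-2-(prop-1-en-2-yl)-2,3-dihydro-1-benzofuran-5-yl]methoxy}propan-2-yl]oct-2-enoate | C=C(C)[C@@H]1Cc2cc(COC(=O)[C@H](C)/C(=C/CCCCC)C(=O)OCC(Cl)(Cl)Cl)ccc2O1
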